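(The runs are simulated with made-up constants, noise included.)

- Follow one unit of substrate through Wednesday's flask, which is the flask asked about, and ask at each moment for its chance of ending in open dimer rather than ring.

| flask | substrate | remark | time |
|---|---|---|---|
| Wednesday's | 0.80 M | the very flask that is asked about, followed so far |  |
| flask | 0.80 M |  | 15 d |

- Wednesday's (time / d: ring / %, open dimer / %, substrate / %): 0.208: 86.7, 5.7, 7.1; 0.625: 94.2, 6.0, 0.3; 1.04: 94.1, 5.6, 0; 1.67: 94.1, 6.0, 0; 2.50: 94.1, 5.8, 0.2; 3.00: 94.3, 5.6, 0.1

(each reading ± 0.3 percentage points)

- percent here means substrate units held: one open dimer counts as two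
- the earlier runs were read with a standard deviation of 0.3 percentage points
- a reading or a percentage of ring counts all its forms, free or not

1. the ring standing at 15 d, as a percentage of the substrate charged
2. the open dimer standing at 15 d, as a percentage of the substrate charged

- I carried the dimer share, open dimer over open dimer plus ring in the readings from 1.04 d on, 5.76%, the selectivity of this flask.
- In the first instants I assumed that open dimer needed two substrate to meet, so its chance fell in step with the substrate left. I put the opening chance at 11.5%, because a chance falling straight to zero averages half its opening value.
- By the first reading of Wednesday's run, at 0.208 d, substrate read 7.1%, so the chance had dropped to 0.817%, and open dimer already read 5.7%.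
- After that, substrate read 0.3% at 0.625 d and 0.1% at the last reading, 3.00 d, so the fork had closed. I committed to 94.2% ring and 5.76% open dimer at 15 d, assuming that the plateau held beyond the readings.
- The forecast, made from the same readings, gave 94.2% ring and 5.8% open dimer: “The simplest expectation is that the plateau persists”.
- The simulation gave 94.2% ring at 15 d, with 61.7% standing as crystals inside that figure, and 5.82% open dimer. Left ten times as long, ring did not move. A run charged with 0.105 M or 1.60 M of substrate would show the forecast wrong: open dimer had moved 5 points at each, while at the charge of this flask it stayed within that up to at least 120 d.

    substrate → ring (k = 0.00850 min⁻¹)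
    2 substrate → open dimer (k = 6.70 × 10⁻⁴ M⁻¹ min⁻¹)
    crystals ⇌ ring, rate k3*(cs3 - [ring]) while solid is left; crystals form when [ring] > cs3 (solubility = 0.260 M, k = 0.270 min⁻¹)

- In the neighbouring flask, charged with 0.20 M, a quarter of the charge, I scaled the share with the charge to 1.44%, and that flask held 98.5% ring and 1.54% open dimer.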